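**Retrosynthetic overview**

- The strategy rests on the C2 bromine of the single benzene ring, held between the carbinol-bearing C1 and the methoxy-bearing C3. The C4 hydroxyl and C3 methoxy steer electrophilic bromine only to C5 and C6, so the C2–Br bond has to be built in with the ring.
- Target ⇐ reduction of the C1 methyl ester ⇐ two electrophilic brominations (C5 ortho to OH, then C6 para to OMe) of methyl 2-bromo-4-hydroxy-3-methoxybenzoate.
- That benzoate ⇐ Diels–Alder benzannulation: ring bonds C2–C3 and C1–C6 are formed from a 1-(dimethylamino)-3-silyloxy-4-methoxybutadiene and methyl 3-bromopropiolate, and the adduct aromatises by loss of dimethylamine.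
- Diene ⇐ O-silylation of an enaminone ⇐ ynone ⇐ N-methoxy-N-methyl-2-methoxyacetamide + ethynyl Grignard reagent; bromoalkyne ⇐ methyl propiolate.
- Ring order: the benzene ring is the only ring and is formed in the cycloaddition; all later steps are substitutions on the finished ring.

Key step: step 5

**Remarks**

- Ring positions are counted throughout from the carbon that carries the ester or carbinol (C1), with Br at C2 and OMe at C3.
- The target is achiral; the only compounds with stereocentres (3 and 10) are racemic, transient species.
- Should the acid in step 5 also remove the silyl group, the product is phenol 12 itself, so steps 5 and 6 converge.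
- Compounds 1, 2 (as a THF solution) and 8 are assumed to be purchased.

**Route**

Step 1
Reactants: 1 N-methoxy-N-methyl-2-methoxyacetamide; 2 ethynylmagnesium bromide
Product: 4 1-methoxybut-3-yn-2-one, via magnesium hemiaminal adduct 3 (not isolated)
Conditions: 2 (1.3 equiv, 0.5 M in THF), THF, 0 °C; inverse quench into 1 M HCl at 0 °C; Et2O extract dried (MgSO4) and used at once as a solution
Reagents that add atoms: none
Why: Weinreb ketone synthesis, in which the amide takes up the alkynyl Grignard reagent once to give chelated adduct 3 that releases the ynone only on quench, and the acidic inverse quench keeps the liberated N,O-dimethylhydroxylamine protonated so that it cannot add to the ynone.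

Step 2
Reactants: 4 1-methoxybut-3-yn-2-one
Product: 5 (E)-4-(dimethylamino)-1-methoxybut-3-en-2-one
Conditions: Me2NH (2 M in THF, 1.2 equiv), Et2O/THF, 0 °C → rt
Reagents that add atoms: dimethylamine, CNC
Why: Aza-Michael (conjugate) addition of a secondary amine to a terminal ynone, which should give the push-pull enaminone as its (E) isomer because a tertiary enaminone has no N–H to hold the (Z) form.

Step 3
Reactants: 5 (E)-4-(dimethylamino)-1-methoxybut-3-en-2-one
Product: 7 (1E,3Z)-1-(dimethylamino)-4-methoxy-3-(tert-butyldimethylsilyloxy)buta-1,3-diene, via potassium Z-enolate 6 (not isolated)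
Conditions: KN(SiMe3)2 (1.05 equiv), THF, −78 °C; then t-BuMe2SiCl (1.1 equiv), −78 °C → rt; filtration under Ar, bulb-to-bulb distillation or use crude
Reagents that add atoms: tert-butyldimethylsilyl chloride, CC(C)(C)[Si](C)(C)Cl
Why: Enolate O-silylation, the standard entry to 1-amino-3-siloxybutadienes: the OCH2 group is the only enolisable position of the vinylogous amide, and potassium bridging the enolate and methoxy oxygens should give the (Z)-enolate 6, so that methoxy ends cis to silyloxy and points outward in the s-cis diene.

Step 4
Reactants: 8 methyl propiolate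
Product: 9 methyl 3-bromopropiolate
Conditions: NBS (1.1 equiv), AgNO3 (0.1 equiv), acetone, rt, dark; lachrymator, used freshly prepared
Reagents that add atoms: N-bromosuccinimide, O=C1CCC(=O)N1Br
Why: Silver-catalysed electrophilic bromination of a terminal alkyne by NBS, a standard preparation of 3-bromopropiolates.

Step 5
Reactants: 7 (1E,3Z)-1-(dimethylamino)-4-methoxy-3-(tert-butyldimethylsilyloxy)buta-1,3-diene; 9 methyl 3-bromopropiolate
Product: 11 methyl 2-bromo-3-methoxy-4-(tert-butyldimethylsilyloxy)benzoate, via cis-aminocyclohexa-1,4-diene cycloadduct 10 (not isolated)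
Conditions: 9 (1.3 equiv), toluene, −20 °C → rt; then AcOH (3 equiv), rt → 40 °C
Reagents that add atoms: none
Why: A normal-electron-demand, asynchronous (4+2) cycloaddition of the s-cis diene in which the bond from the methoxy-bearing diene terminus to the brominated alkyne carbon (arene C2–C3) runs ahead of the bond from the amino-bearing terminus to the ester-bearing alkyne carbon (arene C1–C6); AcOH then protonates the doubly allylic amine of 10, the C–N bond ionises with help from the silyl enol ether oxygen, and loss of the proton on the methoxy carbon gives the arene. The closest known reaction type is the Diels–Alder/elimination benzannulation of 1-amino-3-siloxybutadienes with alkynoates to 4-siloxybenzoates, together with cycloadditions of 3-bromopropiolates as dienophiles, and the step applies it to members of both classes. The benzene ring, the only ring, is closed intermolecularly as a six-membered carbocycle by two C–C bonds formed suprafacially on both partners. No stereocentre survives: the two sp3 carbons of 10, cis through suprafacial addition to the E,Z diene, are erased on aromatisation. The regiochemistry needed (bromine next to methoxy, ester para to silyloxy) follows because the amino and silyloxy donors together make the methoxy-bearing terminus the nucleophilic end against the single opposing methoxy group, while the ester makes the brominated alkyne carbon the electrophilic end. Dimethylamine, not methanol, should leave because nitrogen is the basic site and the cation from C–N ionisation is stabilised by the silyloxy oxygen, whereas C–O ionisation would place charge on the ester-bearing carbon; toluene is chosen to disfavour a zwitterionic addition–bromide-loss pathway.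

Step 6
Reactants: 11 methyl 2-bromo-3-methoxy-4-(tert-butyldimethylsilyloxy)benzoate
Product: 12 methyl 2-bromo-4-hydroxy-3-methoxybenzoate
Conditions: Bu4NF (1.1 equiv), AcOH (1.1 equiv), THF, 0 °C
Reagents that add atoms: none
Why: Fluoride-mediated cleavage of an aryl silyl ether, driven by the Si–F bond, with AcOH buffering so that the methyl ester is not touched.

Step 7
Reactants: 12 methyl 2-bromo-4-hydroxy-3-methoxybenzoate
Product: 13 methyl 2,5-dibromo-4-hydroxy-3-methoxybenzoate
Conditions: Br2 (1.05 equiv), NaOAc (1.5 equiv), AcOH, rt
Reagents that add atoms: bromine, BrBr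
Why: Electrophilic aromatic substitution in which the free C4 hydroxyl directs bromine to its one open ortho position C5 (its para position carries the ester), as in the bromination of vanillin-type phenols, with NaOAc taking up the HBr.

Step 8
Reactants: 13 methyl 2,5-dibromo-4-hydroxy-3-methoxybenzoate
Product: 14 methyl 2,5,6-tribromo-4-hydroxy-3-methoxybenzoate
Conditions: Br2 (2.5 equiv), Fe powder (0.1 equiv), AcOH, 50–60 °C
Reagents that add atoms: bromine, BrBr
Why: Electrophilic aromatic substitution at the last ring C–H, C6, para to the C3 methoxy group, with FeBr3 formed from Fe and Br2 raising the electrophilicity for this deactivated ring in analogy to the second bromination of 5-bromovanillin; the C1 ester cannot be expelled by ipso attack as a para-hydroxybenzylic carbinol could.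

Step 9
Reactants: 14 methyl 2,5,6-tribromo-4-hydroxy-3-methoxybenzoate
Product: 15 2,5,6-tribromo-4-hydroxy-3-methoxybenzyl alcohol (target)
Conditions: (i-Bu)2AlH (4.5 equiv), CH2Cl2, −78 → 0 °C; 10% aq citric acid work-up at 0 °C
Reagents that add atoms: none
Why: Hydride reduction of an ester to the primary alcohol with (i-Bu)2AlH, in which the first equivalent is spent on the phenolic O–H, the excess reduces the hindered ester through the aldehyde stage, and aryl C–Br bonds are inert to this reagent at or below 0 °C.

**Compound list**

1 | N-methoxy-N-methyl-2-methoxyacetamide | COCC(=O)N(C)OC | starting material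
2 | ethynylmagnesium bromide | C#C[Mg]Br | starting material
3 | bromomagnesium salt of 2-[methoxy(methyl)amino]-1-methoxybut-3-yn-2-ol (racemic tetrahedral adduct) | COCC(O[Mg]Br)(C#C)N(C)OC | intermediate
4 | 1-methoxybut-3-yn-2-one | COCC(=O)C#C | intermediate
5 | (E)-4-(dimethylamino)-1-methoxybut-3-en-2-one | COCC(=O)/C=C/N(C)C | intermediate
6 | potassium (1Z,3E)-4-(dimethylamino)-1-methoxybuta-1,3-dien-2-olate | CN(C)/C=C/C([O-])=C/OC.[K+] | intermediate
7 | (1E,3Z)-1-(dimethylamino)-4-methoxy-3-(tert-butyldimethylsilyloxy)buta-1,3-diene | CN(C)/C=C/C(O[Si](C)(C)C(C)(C)C)=C/OC | intermediate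
8 | methyl propiolate | COC(=O)C#C | starting material
9 | methyl 3-bromopropiolate | COC(=O)C#CBr | intermediate
10 | methyl cis-2-bromo-6-(dimethylamino)-3-methoxy-4-(tert-butyldimethylsilyloxy)cyclohexa-1,4-diene-1-carboxylate (racemic, OMe and NMe2 cis) | COC(=O)C1=C(Br)[C@@H](OC)C(O[Si](C)(C)C(C)(C)C)=C[C@H]1N(C)C | intermediate
11 | methyl 2-bromo-3-methoxy-4-(tert-butyldimethylsilyloxy)benzoate | COC(=O)c1ccc(O[Si](C)(C)C(C)(C)C)c(OC)c1Br | intermediate
12 | methyl 2-bromo-4-hydroxy-3-methoxybenzoate | COC(=O)c1ccc(O)c(OC)c1Br | intermediate
13 | methyl 2,5-dibromo-4-hydroxy-3-methoxybenzoate | COC(=O)c1cc(Br)c(O)c(OC)c1Br | intermediate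
14 | methyl 2,5,6-tribromo-4-hydroxy-3-methoxybenzoate | COC(=O)c1c(Br)c(Br)c(O)c(OC)c1Br | intermediate
15 | 2,5,6-tribromo-4-hydroxy-3-methoxybenzyl alcohol | COc1c(O)c(Br)c(Br)c(CO)c1Br | target

**Step count and risks**

Total step count: 9. Longest linear sequence: 8 steps (steps 1, 2, 3, 5, 6, 7, 8, 9 from amide 1); step 4 is a one-step side branch.

Steps most likely to fail:

1. Step 5. Instead of closing the ring, the electron-rich diene (or dimethylamine set free early) may add to the bromoalkyne stepwise and expel bromide, or take up bromine by halophilic attack, so that the dienophile is consumed without cycloaddition. Loss of methanol in place of the amine on aromatisation is a lesser concern. Fallback: setting out from diene 7 and the bromine-free alkyne 8, the same cycloaddition–elimination (toluene, rt; then AcOH) should give, through methyl cis-6-(dimethylamino)-3-methoxy-4-(tert-butyldimethylsilyloxy)cyclohexa-1,4-diene-1-carboxylate F1, methyl 3-methoxy-4-(tert-butyldimethylsilyloxy)benzoate F2. Magnesiation with TMPMgCl·LiCl (TMP = 2,2,6,6-tetramethylpiperidide; THF, 0 °C) is expected at C2, where ester and methoxy direct together, as in the in-between metalation of 3,4-dialkoxybenzoic acid derivatives. This gives the C2 arylmagnesium chloride F3, which 1,2-dibromo-1,1,2,2-tetrachloroethane converts into bromide 11, where the route is rejoined.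

2. Step 8. Substitution may stall on a ring that carries two bromines and an ester and whose C3 methoxy group is twisted out of conjugation by its two ortho neighbours, and forcing may cleave the methyl ether with HBr. Fallback: setting out from silyl ether 11, the C6 bromine is placed by directed metalation before the phenol is freed. TMPMgCl·LiCl (THF, −20 °C) removes the only proton ortho to the ester to give the C6 arylmagnesium chloride F4, which 1,2-dibromo-1,1,2,2-tetrachloroethane converts into methyl 2,6-dibromo-3-methoxy-4-(tert-butyldimethylsilyloxy)benzoate F5. Bu4NF/AcOH (THF, 0 °C) gives methyl 2,6-dibromo-4-hydroxy-3-methoxybenzoate F6, and Br2/NaOAc/AcOH brominates its last C–H, C5 ortho to the hydroxyl, to rejoin the route at 14.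

3. Step 9. Reduction may stop short on an ester flanked by two bromines and deactivated by the para aluminium phenoxide, or the benzylic oxygen may be lost through a quinone methide followed by further hydride delivery. Fallback: setting out from 14, the phenol is masked with t-BuMe2SiOTf/2,6-lutidine (CH2Cl2, 0 °C) as methyl 2,5,6-tribromo-3-methoxy-4-(tert-butyldimethylsilyloxy)benzoate F7, which has no phenoxide to deactivate the ester or open a quinone methide path. (i-Bu)2AlH (CH2Cl2, −78 → 0 °C) should give [2,5,6-tribromo-3-methoxy-4-(tert-butyldimethylsilyloxy)phenyl]methanol F8, and Bu4NF/AcOH (THF, 0 °C) frees the phenol to arrive at target 15.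

**Further compounds**

F1 | step 5 | methyl cis-6-(dimethylamino)-3-methoxy-4-(tert-butyldimethylsilyloxy)cyclohexa-1,4-diene-1-carboxylate (racemic) | COC(=O)C1=C[C@@H](OC)C(O[Si](C)(C)C(C)(C)C)=C[C@H]1N(C)C
F2 | step 5 | methyl 3-methoxy-4-(tert-butyldimethylsilyloxy)benzoate | COC(=O)c1ccc(O[Si](C)(C)C(C)(C)C)c(OC)c1
F3 | step 5 | [6-(methoxycarbonyl)-2-methoxy-3-(tert-butyldimethylsilyloxy)phenyl]magnesium chloride | COC(=O)c1ccc(O[Si](C)(C)C(C)(C)C)c(OC)c1[Mg]Cl
F4 | step 8 | [3-bromo-2-(methoxycarbonyl)-4-methoxy-5-(tert-butyldimethylsilyloxy)phenyl]magnesium chloride | COC(=O)c1c([Mg]Cl)cc(O[Si](C)(C)C(C)(C)C)c(OC)c1Br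
F5 | step 8 | methyl 2,6-dibromo-3-methoxy-4-(tert-butyldimethylsilyloxy)benzoate | COC(=O)c1c(Br)cc(O[Si](C)(C)C(C)(C)C)c(OC)c1Br
F6 | step 8 | methyl 2,6-dibromo-4-hydroxy-3-methoxybenzoate | COC(=O)c1c(Br)cc(O)c(OC)c1Br
F7 | step 9 | methyl 2,5,6-tribromo-3-methoxy-4-(tert-butyldimethylsilyloxy)benzoate | COC(=O)c1c(Br)c(Br)c(O[Si](C)(C)C(C)(C)C)c(OC)c1Br
F8 | step 9 | [2,5,6-tribromo-3-methoxy-4-(tert-butyldimethylsilyloxy)phenyl]methanol | OCc1c(Br)c(Br)c(O[Si](C)(C)C(C)(C)C)c(OC)c1Br
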